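## Structural features

The target is a flavanone: aromatic ring A is fused to the dihydropyranone ring C (O1, C2, C3, the C4 ketone, C4a, C8a), and C2 carries ring B, a 2,4,6-trihydroxyphenyl group. Ring A is a phloroglucinol unit whose three oxygens are O1 on C8a and the hydroxyls on C5 and C7. C6, between C5 and C7, bears the lavandulyl chain: C1'' is the benzylic CH2, C2'' the methine with the isopropenyl group, and C3'' the CH2 of the prenyl arm. The two stereocenters, C2 (S) and C2'' (R), lie on opposite sides of ring A and cannot direct each other, so each needs its own control element. The C2–O1 benzylic ether is β to the ketone and attached to a very electron-rich ring B. It opens by retro-oxa-Michael reaction or ionisation under base or acid, which epimerises C2 and, through the free C5 hydroxyl, can move the chain from C6 to C8. The isopropenyl and prenyl double bonds sit next to ortho phenols, cyclise to chromans under acid and rule out hydrogenolysis. The real difficulty is C2'': an open-chain tertiary allylic carbon with three sterically similar carbon arms, which must be attached at exactly one ring A carbon. The key step uses two facts: C6 is flanked by two oxygens and is the easiest ring position to turn into an aryl anion, and C2'' sits between C1'' and C3'' as the α-carbon of an acrylate sits between its β-carbon and an electrophile, the acyl carbon later becoming the isopropenyl carbon.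

## Logic of the disconnections

29 from 27. The five O–CH2OCH3 bonds on the oxygens of C5, C7, C2', C4' and C6' are cut last. All earlier steps then run on robust acetals and no free phenol ever sits beside the isopropenyl group before the end. The forward step must remove five acetals without free acid (C2–O1 ionisation, chroman formation) and without base (ring opening).

27 from 26. The O1–C2 bond is cut. This is the natural seam of a flavanone, and it makes C2 the last stereocenter to be set, so it meets only one further step. The precursor is an open-chain chalcone. The forward step needs the C8a hydroxyl as the only free ring A oxygen, so that closure has a single constitutional outcome, and a catalyst that selects the enone face.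

26 from 25, and 25 from 17 plus 22. First the O–Si bond on the C8a oxygen, then the C4–C4a bond between ring A and the carbonyl carbon. Ring B and the three-carbon bridge arrive in one piece and the route becomes convergent. The forward step needs an aryl anion at C4a that attacks the amide carbonyl and not the β-carbon, and a silyl ether that stays on until the ketone is in place.

22 from 19 and 20; 19 from 18. The Cα=Cβ double bond is cut by an olefination, and the three acetal C–O bonds of ring B are cut back to the commercial aldehyde. The demand is E geometry and a phenoxide-free, non-enolisable aldehyde.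

17 from 16. The C4a–Br bond is cut. C4a and C8 are equivalent in 16, so the halogenation has no regiochemical question and only has to stop at one bromine and spare the alkenes.

16 from 15, 15 from 13, 13 from 12. The C=CH2 bond, then the C–CH3 bond, then the acyl C–N bond: the isopropenyl carbon is traced back to the imide carbonyl carbon. Each forward step must leave C2'' untouched while it is α to a carbonyl.

12 from 3, 7 and 8. The C6–C1'' and C2''–C3'' bonds are cut in one operation. Three simple pieces result and the only stereocenter of the chain is set where two bonds form. The forward step needs metalation of 3 only between its two acetals, 1,4-addition, and face-selective alkylation of the resulting enolate.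

3 from 2 from 1; 7 from 4 and 5. Two acetal C–O bonds and one Si–O bond lead back to the symmetric triol, and the N-acyl bond leads back to the auxiliary and the acid chloride. The one demand is mono-silylation of a triol with three equal hydroxyls.

## Other disconnections considered

Alternative 1: The cut is the C4–C4a bond of ring C, with O1–C2 already in place. In the forward key step the activated carboxyl of (3S)-3-aryl-3-aryloxypropanoic acid A2 acylates one of the two equivalent carbons ortho to the ether oxygen and gives flavanone A1.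
- In favour: the two ortho positions are interchangeable, so closure has one constitutional outcome. C2 enters as a finished stereocenter and is not created on an equilibrating chalcone. The acetates on ring B withdraw electron density from C2 and make the C2–O1 bond less prone to ionisation than with acetal-protected ring B; on this point the alternative is the better plan.
- Against: the configuration at C2 would have to be set by intermolecular C–O bond formation at a benzylic carbon with two ortho substituents, which is harder than an intramolecular closure. The activated β-aryloxy acid can lose the phenoxide by β-elimination before it acylates, which erases C2. Acylation needs Lewis or Brønsted acid next to silyl ethers and an isopropenyl group. A2 already contains C2'' on ring A, so the lavandulyl problem is left unsolved and a step like the chosen key step is still required.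
- Comparison: structurally it forms C4–C4a instead of O1–C2. Mechanistically it replaces a reversible conjugate addition by an irreversible electrophilic substitution. In regiocontrol the two plans are equal, since both rely on the same local symmetry of ring A. The step count after the chain is in place is about equal.

Alternative 2: The cut is the C1''–C2'' bond, together with a temporary aryl ester C–O bond that is absent from the target. In the forward key step fluoride desilylates benzylic bromide A4, which loses bromide to give ortho-quinone methide A5. A chiral carbene catalyst converts acyl imidazole A6 into its catalyst-bound enolate, which adds to the methide carbon and then acylates the phenoxide to give lactone A3.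
- In favour: C2'' is set by a catalyst and not by a stoichiometric auxiliary, which is better in economy of chirality. The lactone carbonyl serves as the later isopropenyl carbon, as the imide carbonyl does in the chosen plan (equal).
- Against: in A3 the stereocenter is α to an aryl ester and is formed under basic conditions, so enolisation threatens it. Plain alkyl-substituted enolates are the less well-behaved partners of this annulation. A4 is an electron-rich benzylic bromide that needs several more steps than the two leading to 3. Opening A3 to the methyl ketone frees a phenol beside the chain, which can close onto the ketone and later onto the isopropenyl group. The oxygen that the lactone marks is a flanking one, whereas the para oxygen is the one that must be told apart.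
- Comparison: structurally a ring A electrophile meets a chain nucleophile at C1''–C2''; the chosen plan joins a ring A nucleophile at C6–C1'' and adds the prenyl arm in the same flask. Mechanistically catalyst-controlled enantioface selection stands against auxiliary-controlled diastereoface selection on a chelated enolate, the latter being easier to predict here. The alternative is about three steps longer.

Alternative 3: The cut removes three ring A bonds (C5–C6, C7–C8, C4a–C5), so ring A is built around the finished side chain. In the forward key step cyclobutenone A8 opens on heating to vinylketene A10, which adds to siloxyalkyne A9 in a [2+2] cycloaddition. Four-electron ring opening, six-electron ring closure and tautomerisation then give phenol A7.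
- In favour: the cascade fixes the position of the chain, so no metalation regiochemistry arises (equal in certainty to metalation between two acetals). The three ring A oxygens emerge in three different forms, which is better than a statistical mono-silylation. Conditions are neutral.
- Against: A9 must already hold the complete lavandulyl group with C2'' set, so an asymmetric alkylation is still needed, followed by ynolate homologation and silylation. The heat required exposes the two alkenes of A9, themselves ketenophiles, to side reactions. A8 is not a stock compound. In A7 the acetal sits on the para oxygen, the one that must be free for ring C, so protecting groups have to be exchanged.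
- Comparison: structurally ring A becomes a product instead of a starting material. Mechanistically a pericyclic cascade replaces polar organometallic steps. Step economy is worse, because the chosen plan obtains ring A from a stock triol in two steps.

Key step: step 4

Remark on the chemistry: flavanone numbering is used throughout (ring B primed, lavandulyl C1'' to C3''). The sense of induction in step 13 is set by the choice between the two pseudo-enantiomers of the catalyst.

## Route

Step 1
Reactants: 1 phloroglucinol (benzene-1,3,5-triol, anhydrous)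
Product: 2 5-(triisopropylsilyloxy)benzene-1,3-diol
Conditions: TIPSCl (1.0 equiv), imidazole, 1 (3 equiv), DMF, 0 °C to rt
Reagents that add atoms: triisopropylsilyl chloride, CC(C)[Si](Cl)(C(C)C)C(C)C
Why: O-silylation of a phenol; the threefold excess of the cheap triol biases the statistical reaction towards the mono ether, and unreacted triol is removed by aqueous washing.

Step 2
Reactants: 2 5-(triisopropylsilyloxy)benzene-1,3-diol
Product: 3 1,3-bis(methoxymethoxy)-5-(triisopropylsilyloxy)benzene
Conditions: MOMCl (3 equiv), i-Pr2NEt, CH2Cl2, 0 °C to rt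
Reagents that add atoms: chloromethyl methyl ether, COCCl
Why: Amine-mediated O-alkylation of both phenols (acetal formation); the hindered aryl silyl ether is inert to the amine base.

Step 3
Reactants: 4 (R)-4-benzyloxazolidin-2-one; 5 acryloyl chloride
Product: 7 (R)-3-acryloyl-4-benzyloxazolidin-2-one, via bromomagnesium imide salt 6 (not isolated)
Conditions: MeMgBr (1.0 equiv), THF, 0 °C; then 5, −78 °C to 0 °C
Reagents that add atoms: none
Why: N-acylation of the magnesium salt of the oxazolidinone; low temperature and the absence of free amine keep the acrylimide from polymerising, and the auxiliary stereocenter is not involved.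

Step 4
Reactants: 3 1,3-bis(methoxymethoxy)-5-(triisopropylsilyloxy)benzene; 7 (R)-3-acryloyl-4-benzyloxazolidin-2-one; 8 prenyl bromide (1-bromo-3-methylbut-2-ene)
Product: 12 (R)-4-benzyl-3-[(2R)-2-{[2,6-bis(methoxymethoxy)-4-(triisopropylsilyloxy)phenyl]methyl}-5-methylhex-4-enoyl]oxazolidin-2-one, via aryllithium 9 (not isolated), via lithium diarylcuprate 10 (not isolated), via lithium Z-enolate 11 (not isolated)
Conditions: 3 (2.2 equiv), n-BuLi (2.2 equiv), THF, 0 °C; CuBr·SMe2 (0.5 equiv per ArLi), −40 °C; 7 (1.0 equiv, slow addition), −78 °C; 8 (4 equiv), −78 to −10 °C; aq NH4Cl/NH3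
Reagents that add atoms: none
Why: n-BuLi removes the ring proton between the two MOM ethers (directed ortho-metalation; the bulky, non-coordinating silyl ether shields its own neighbours), and CuBr·SMe2 converts aryllithium 9 into the diarylcuprate 10 of monovalent copper. Cuprate 10 transfers one aryl group to the β-carbon of the lithium-chelated s-cis acrylimide 7 (π-complex, then reductive elimination), forming C6–C1'' and giving the chelated Z lithium enolate 11; the second aryl ligand returns as 3 on work-up. Enolate 11 is the same species as in an auxiliary-directed imide alkylation and attacks the primary carbon of 8 in an SN2 reaction, forming C2''–C3''. The closest known reaction type is the tandem organocopper conjugate addition and enolate trapping of N-enoyl oxazolidinones, with the allylic bromide in place of the usual halogen or proton electrophile. No ring is closed. The one new stereocenter, C2'', is controlled by the (R)-4-benzyl group: in the rigid chelate it covers one enolate face, 8 enters from the other, and because the CH2Ar arm outranks the prenyl arm the result is 2R. The step needs 1,4- over 1,2-addition (soft cuprate, unhindered β-carbon), monoaddition without Michael oligomerisation (7 added slowly to excess 10 at −78 °C), α- and not γ-attack on 8 (lithium enolate, no polar cosolvent) and high facial selectivity (chelation kept intact in THF).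

Step 5
Reactants: 12 (R)-4-benzyl-3-[(2R)-2-{[2,6-bis(methoxymethoxy)-4-(triisopropylsilyloxy)phenyl]methyl}-5-methylhex-4-enoyl]oxazolidin-2-one
Product: 13 (2R)-2-{[2,6-bis(methoxymethoxy)-4-(triisopropylsilyloxy)phenyl]methyl}-N-methoxy-N,5-dimethylhex-4-enamide
Conditions: MeNH(OMe)·HCl, AlMe3, CH2Cl2, −15 °C to rt; Rochelle salt work-up
Reagents that add atoms: N,O-dimethylhydroxylamine hydrochloride, CNOC.Cl
Why: Aluminium amide aminolysis of the exocyclic imide carbonyl (Weinreb amide formation); the reagent is not basic enough to enolise the imide, so C2'' should be retained, and auxiliary 4 is released for reuse.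

Step 6
Reactants: 13 (2R)-2-{[2,6-bis(methoxymethoxy)-4-(triisopropylsilyloxy)phenyl]methyl}-N-methoxy-N,5-dimethylhex-4-enamide
Product: 15 (3R)-3-{[2,6-bis(methoxymethoxy)-4-(triisopropylsilyloxy)phenyl]methyl}-6-methylhept-5-en-2-one, via magnesium hemiaminal chelate 14 (not isolated)
Conditions: MeMgBr, THF, 0 °C; aq NH4Cl
Reagents that add atoms: methylmagnesium bromide, C[Mg]Br
Why: Weinreb ketone synthesis; chelate 14 persists until the quench, so there is no over-addition and the ketone never meets the basic reagent that could epimerise its α-carbon.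

Step 7
Reactants: 15 (3R)-3-{[2,6-bis(methoxymethoxy)-4-(triisopropylsilyloxy)phenyl]methyl}-6-methylhept-5-en-2-one
Product: 16 {3,5-bis(methoxymethoxy)-4-[(2R)-5-methyl-2-(prop-1-en-2-yl)hex-4-en-1-yl]phenoxy}tri(propan-2-yl)silane
Conditions: Cp2TiMe2, toluene/THF, 70 °C, dark
Reagents that add atoms: dimethyltitanocene, C[Ti](C)(C1C=CC=C1)C1C=CC=C1
Why: Petasis methylenation through the titanocene methylidene and an oxatitanacyclobutane; the reagent is not basic, so the α-stereocenter passes unchanged into the lavandulyl group, after which it is no longer acidic.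

Step 8
Reactants: 16 {3,5-bis(methoxymethoxy)-4-[(2R)-5-methyl-2-(prop-1-en-2-yl)hex-4-en-1-yl]phenoxy}tri(propan-2-yl)silane
Product: 17 {2-bromo-3,5-bis(methoxymethoxy)-4-[(2R)-5-methyl-2-(prop-1-en-2-yl)hex-4-en-1-yl]phenoxy}tri(propan-2-yl)silane
Conditions: NBS (1.0 equiv), CH2Cl2, −40 to 0 °C, dark
Reagents that add atoms: N-bromosuccinimide, O=C1CCC(=O)N1Br
Why: Electrophilic aromatic bromination; the two free ring positions are constitutionally equivalent, so only one monobromide can form, and the tri-oxygenated arene is far more nucleophilic than the two alkenes.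

Step 9
Reactants: 18 2,4,6-trihydroxybenzaldehyde
Product: 19 2,4,6-tris(methoxymethoxy)benzaldehyde
Conditions: NaH, MOMCl (3.6 equiv), THF/DMF, 0 °C to rt
Reagents that add atoms: chloromethyl methyl ether, COCCl
Why: Threefold O-alkylation of the sodium phenoxides; the strong base is needed because the two hydroxyls hydrogen-bonded to the aldehyde react sluggishly with amine bases.

Step 10
Reactants: 19 2,4,6-tris(methoxymethoxy)benzaldehyde; 20 diethyl {2-[methoxy(methyl)amino]-2-oxoethyl}phosphonate
Product: 22 (2E)-N-methoxy-N-methyl-3-[2,4,6-tris(methoxymethoxy)phenyl]prop-2-enamide, via sodium phosphonate anion 21 (not isolated)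
Conditions: NaH, THF, 0 °C; then 19, 0 °C to rt
Reagents that add atoms: none
Why: Horner–Wadsworth–Emmons olefination; the stabilised phosphonate anion gives the E alkene, and the aldehyde has no enolisable position.

Step 11
Reactants: 17 {2-bromo-3,5-bis(methoxymethoxy)-4-[(2R)-5-methyl-2-(prop-1-en-2-yl)hex-4-en-1-yl]phenoxy}tri(propan-2-yl)silane; 22 (2E)-N-methoxy-N-methyl-3-[2,4,6-tris(methoxymethoxy)phenyl]prop-2-enamide
Product: 25 (2E)-1-{2,4-bis(methoxymethoxy)-3-[(2R)-5-methyl-2-(prop-1-en-2-yl)hex-4-en-1-yl]-6-(triisopropylsilyloxy)phenyl}-3-[2,4,6-tris(methoxymethoxy)phenyl]prop-2-en-1-one, via aryllithium 23 (not isolated), via lithium hemiaminal adduct 24 (not isolated)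
Conditions: n-BuLi (1.0 equiv), THF, −78 °C; 22, −78 to −20 °C; aq NH4Cl
Reagents that add atoms: none
Why: Bromine–lithium exchange followed by acyl substitution on the Weinreb amide; adduct 24 blocks a second addition, and the hindered aryllithium together with the electron-rich β-aryl group favours 1,2- over 1,4-attack.

Step 12
Reactants: 25 (2E)-1-{2,4-bis(methoxymethoxy)-3-[(2R)-5-methyl-2-(prop-1-en-2-yl)hex-4-en-1-yl]-6-(triisopropylsilyloxy)phenyl}-3-[2,4,6-tris(methoxymethoxy)phenyl]prop-2-en-1-one
Product: 26 (2E)-1-{6-hydroxy-2,4-bis(methoxymethoxy)-3-[(2R)-5-methyl-2-(prop-1-en-2-yl)hex-4-en-1-yl]phenyl}-3-[2,4,6-tris(methoxymethoxy)phenyl]prop-2-en-1-one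
Conditions: TBAF, AcOH (1:1), THF, 0 °C
Reagents that add atoms: none
Why: Fluoride cleavage of the aryl silyl ether; buffering with acetic acid delivers the phenol and not the phenoxide, so no base-induced, unselective ring closure precedes step 13.

Step 13
Reactants: 26 (2E)-1-{6-hydroxy-2,4-bis(methoxymethoxy)-3-[(2R)-5-methyl-2-(prop-1-en-2-yl)hex-4-en-1-yl]phenyl}-3-[2,4,6-tris(methoxymethoxy)phenyl]prop-2-en-1-one
Product: 27 (2S)-5,7-bis(methoxymethoxy)-6-[(2R)-5-methyl-2-(prop-1-en-2-yl)hex-4-en-1-yl]-2-[2,4,6-tris(methoxymethoxy)phenyl]-2,3-dihydro-4H-chromen-4-one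
Conditions: 1-[3,5-bis(trifluoromethyl)phenyl]-3-(6'-methoxycinchonan-9-yl)thiourea (15 mol%, 9-epi-quinidine or 9-epi-quinine series, the pseudo-enantiomer giving 27), toluene, rt
Reagents that add atoms: none
Why: Organocatalytic intramolecular oxa-Michael addition (6-endo-trig) of the C8a hydroxyl to the enone; the quinuclidine nitrogen activates the phenol and the thiourea binds the carbonyl, so the catalyst chooses the enone face and should set C2 as S, the remote C2'' having no influence.

Step 14
Reactants: 27 (2S)-5,7-bis(methoxymethoxy)-6-[(2R)-5-methyl-2-(prop-1-en-2-yl)hex-4-en-1-yl]-2-[2,4,6-tris(methoxymethoxy)phenyl]-2,3-dihydro-4H-chromen-4-one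
Product: 29 (2S)-5,7-dihydroxy-6-[(2R)-5-methyl-2-(prop-1-en-2-yl)hex-4-en-1-yl]-2-(2,4,6-trihydroxyphenyl)-2,3-dihydro-4H-chromen-4-one, via pentakis(trimethylsilyl) ether 28 (not isolated)
Conditions: TMSOTf, 2,2'-bipyridyl, MeCN, 0 °C to rt; then H2O, rt
Reagents that add atoms: none
Why: Silyl triflate–bipyridyl cleavage of aromatic MOM ethers: each acetal is exchanged for an aryl trimethylsilyl ether under buffered, non-protic conditions and water then hydrolyses the silyl ethers; neither free acid nor base is present, which protects the C2–O1 bond and the isopropenyl group.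

## Compound list

1 | phloroglucinol (benzene-1,3,5-triol) | Oc1cc(O)cc(O)c1 | starting material
2 | 5-(triisopropylsilyloxy)benzene-1,3-diol | Oc1cc(O)cc(O[Si](C(C)C)(C(C)C)C(C)C)c1 | intermediate
3 | 1,3-bis(methoxymethoxy)-5-(triisopropylsilyloxy)benzene | COCOc1cc(O[Si](C(C)C)(C(C)C)C(C)C)cc(OCOC)c1 | intermediate
4 | (R)-4-benzyloxazolidin-2-one | O=C1N[C@H](Cc2ccccc2)CO1 | starting material
5 | acryloyl chloride | C=CC(=O)Cl | starting material
6 | bromomagnesium salt of (R)-4-benzyloxazolidin-2-one (not isolated) | O=C1N([Mg]Br)[C@H](Cc2ccccc2)CO1 | intermediate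
7 | (R)-3-acryloyl-4-benzyloxazolidin-2-one | C=CC(=O)N1[C@H](Cc2ccccc2)COC1=O | intermediate
8 | prenyl bromide (1-bromo-3-methylbut-2-ene) | CC(C)=CCBr | starting material
9 | [2,6-bis(methoxymethoxy)-4-(triisopropylsilyloxy)phenyl]lithium (not isolated) | [Li]c1c(OCOC)cc(O[Si](C(C)C)(C(C)C)C(C)C)cc1OCOC | intermediate
10 | lithium bis[2,6-bis(methoxymethoxy)-4-(triisopropylsilyloxy)phenyl]cuprate of monovalent copper (not isolated) | [Li+].COCOc1cc(O[Si](C(C)C)(C(C)C)C(C)C)cc(OCOC)c1[Cu-]c1c(OCOC)cc(O[Si](C(C)C)(C(C)C)C(C)C)cc1OCOC | intermediate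
11 | lithium (Z)-enolate of (R)-4-benzyl-3-{3-[2,6-bis(methoxymethoxy)-4-(triisopropylsilyloxy)phenyl]propanoyl}oxazolidin-2-one (not isolated) | [Li]O/C(=C\Cc1c(OCOC)cc(O[Si](C(C)C)(C(C)C)C(C)C)cc1OCOC)N1[C@H](Cc2ccccc2)COC1=O | intermediate
12 | (R)-4-benzyl-3-[(2R)-2-{[2,6-bis(methoxymethoxy)-4-(triisopropylsilyloxy)phenyl]methyl}-5-methylhex-4-enoyl]oxazolidin-2-one | O=C(N1[C@H](Cc2ccccc2)COC1=O)[C@H](CC=C(C)C)Cc1c(OCOC)cc(O[Si](C(C)C)(C(C)C)C(C)C)cc1OCOC | intermediate
13 | (2R)-2-{[2,6-bis(methoxymethoxy)-4-(triisopropylsilyloxy)phenyl]methyl}-N-methoxy-N,5-dimethylhex-4-enamide | CON(C)C(=O)[C@H](CC=C(C)C)Cc1c(OCOC)cc(O[Si](C(C)C)(C(C)C)C(C)C)cc1OCOC | intermediate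
14 | bromomagnesium alkoxide of the methyl adduct of 13, N,O-chelated hemiaminal (not isolated) | CON(C)C(C)(O[Mg]Br)[C@H](CC=C(C)C)Cc1c(OCOC)cc(O[Si](C(C)C)(C(C)C)C(C)C)cc1OCOC | intermediate
15 | (3R)-3-{[2,6-bis(methoxymethoxy)-4-(triisopropylsilyloxy)phenyl]methyl}-6-methylhept-5-en-2-one | CC(=O)[C@H](CC=C(C)C)Cc1c(OCOC)cc(O[Si](C(C)C)(C(C)C)C(C)C)cc1OCOC | intermediate
16 | {3,5-bis(methoxymethoxy)-4-[(2R)-5-methyl-2-(prop-1-en-2-yl)hex-4-en-1-yl]phenoxy}tri(propan-2-yl)silane | C=C(C)[C@H](CC=C(C)C)Cc1c(OCOC)cc(O[Si](C(C)C)(C(C)C)C(C)C)cc1OCOC | intermediate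
17 | {2-bromo-3,5-bis(methoxymethoxy)-4-[(2R)-5-methyl-2-(prop-1-en-2-yl)hex-4-en-1-yl]phenoxy}tri(propan-2-yl)silane | C=C(C)[C@H](CC=C(C)C)Cc1c(OCOC)cc(O[Si](C(C)C)(C(C)C)C(C)C)c(Br)c1OCOC | intermediate
18 | 2,4,6-trihydroxybenzaldehyde | O=Cc1c(O)cc(O)cc1O | starting material
19 | 2,4,6-tris(methoxymethoxy)benzaldehyde | O=Cc1c(OCOC)cc(OCOC)cc1OCOC | intermediate
20 | diethyl {2-[methoxy(methyl)amino]-2-oxoethyl}phosphonate | CCOP(=O)(CC(=O)N(C)OC)OCC | starting material
21 | sodium salt of the carbanion of 20 (not isolated) | CCOP(=O)(OCC)[CH-]C(=O)N(C)OC.[Na+] | intermediate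
22 | (2E)-N-methoxy-N-methyl-3-[2,4,6-tris(methoxymethoxy)phenyl]prop-2-enamide | CON(C)C(=O)/C=C/c1c(OCOC)cc(OCOC)cc1OCOC | intermediate
23 | {2,4-bis(methoxymethoxy)-3-[(2R)-5-methyl-2-(prop-1-en-2-yl)hex-4-en-1-yl]-6-(triisopropylsilyloxy)phenyl}lithium (not isolated) | C=C(C)[C@H](CC=C(C)C)Cc1c(OCOC)cc(O[Si](C(C)C)(C(C)C)C(C)C)c([Li])c1OCOC | intermediate
24 | lithium alkoxide of the adduct of 23 to 22, N,O-chelated hemiaminal (not isolated) | C=C(C)[C@H](CC=C(C)C)Cc1c(OCOC)cc(O[Si](C(C)C)(C(C)C)C(C)C)c(C(O[Li])(N(C)OC)/C=C/c2c(OCOC)cc(OCOC)cc2OCOC)c1OCOC | intermediate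
25 | (2E)-1-{2,4-bis(methoxymethoxy)-3-[(2R)-5-methyl-2-(prop-1-en-2-yl)hex-4-en-1-yl]-6-(triisopropylsilyloxy)phenyl}-3-[2,4,6-tris(methoxymethoxy)phenyl]prop-2-en-1-one | C=C(C)[C@H](CC=C(C)C)Cc1c(OCOC)cc(O[Si](C(C)C)(C(C)C)C(C)C)c(C(=O)/C=C/c2c(OCOC)cc(OCOC)cc2OCOC)c1OCOC | intermediate
26 | (2E)-1-{6-hydroxy-2,4-bis(methoxymethoxy)-3-[(2R)-5-methyl-2-(prop-1-en-2-yl)hex-4-en-1-yl]phenyl}-3-[2,4,6-tris(methoxymethoxy)phenyl]prop-2-en-1-one | C=C(C)[C@H](CC=C(C)C)Cc1c(OCOC)cc(O)c(C(=O)/C=C/c2c(OCOC)cc(OCOC)cc2OCOC)c1OCOC | intermediate
27 | (2S)-5,7-bis(methoxymethoxy)-6-[(2R)-5-methyl-2-(prop-1-en-2-yl)hex-4-en-1-yl]-2-[2,4,6-tris(methoxymethoxy)phenyl]-2,3-dihydro-4H-chromen-4-one | C=C(C)[C@H](CC=C(C)C)Cc1c(OCOC)cc2c(c1OCOC)C(=O)C[C@@H](c1c(OCOC)cc(OCOC)cc1OCOC)O2 | intermediate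
28 | (2S)-6-[(2R)-5-methyl-2-(prop-1-en-2-yl)hex-4-en-1-yl]-5,7-bis(trimethylsilyloxy)-2-[2,4,6-tris(trimethylsilyloxy)phenyl]-2,3-dihydro-4H-chromen-4-one (not isolated) | C=C(C)[C@H](CC=C(C)C)Cc1c(O[Si](C)(C)C)cc2c(c1O[Si](C)(C)C)C(=O)C[C@@H](c1c(O[Si](C)(C)C)cc(O[Si](C)(C)C)cc1O[Si](C)(C)C)O2 | intermediate
29 | (2S)-5,7-dihydroxy-6-[(2R)-5-methyl-2-(prop-1-en-2-yl)hex-4-en-1-yl]-2-(2,4,6-trihydroxyphenyl)-2,3-dihydro-4H-chromen-4-one | C=C(C)[C@H](CC=C(C)C)Cc1c(O)cc2c(c1O)C(=O)C[C@@H](c1c(O)cc(O)cc1O)O2 | target

## Step count and least certain steps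

Total step count: 14. Longest linear sequence: 11 steps (steps 1, 2, 4, 5, 6, 7, 8, 11, 12, 13, 14). Steps 3, 9 and 10 are side branches.

Step 4 (key step). The most likely failure is slow or unselective trapping of enolate 11:
- Michael oligomerisation with unreacted 7;
- proton quench during a sluggish alkylation;
- copper-mediated γ-attack on 8;
- consumption of 8 by the residual arylcopper;
- loss of facial selectivity if the lithium chelate is broken.

Fallback, setting out from 3 and 7 and returning at 12: the same cuprate addition is run alone and quenched with NH4Cl to give (R)-4-benzyl-3-{3-[2,6-bis(methoxymethoxy)-4-(triisopropylsilyloxy)phenyl]propanoyl}oxazolidin-2-one F1. F1 is then deprotonated with NaHMDS in THF at −78 °C and the sodium Z-enolate is alkylated with 8. This is the standard auxiliary-directed alkylation and passes through the same chelated enolate geometry, so it should give the same 2R centre of 12.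

Step 13. The likely failures are poor facial selectivity, erosion of the C2 configuration by reversible ring opening under the basic catalyst, and slow closure onto the hindered, electron-rich β-carbon. Fallback, setting out from 26 and returning at 27: closure with NaOAc in refluxing ethanol gives 27 together with its C2 epimer, (2R)-5,7-bis(methoxymethoxy)-6-[(2R)-5-methyl-2-(prop-1-en-2-yl)hex-4-en-1-yl]-2-[2,4,6-tris(methoxymethoxy)phenyl]-2,3-dihydro-4H-chromen-4-one F2. The mixture is then submitted to asymmetric transfer hydrogenation with the enantiomer of RuCl(p-cymene)(TsDPEN) matched to the 2R epimer, in HCO2H/Et3N. F2 should be reduced faster, to (2R,4R)-5,7-bis(methoxymethoxy)-6-[(2R)-5-methyl-2-(prop-1-en-2-yl)hex-4-en-1-yl]-2-[2,4,6-tris(methoxymethoxy)phenyl]-3,4-dihydro-2H-chromen-4-ol F3, while 27 is left as the ketone and separated by chromatography. At most half of the material can be recovered this way.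

Step 14. The likely failures are epimerisation at C2 through opening of the C2–O1 bond, addition of a freed phenol to the isopropenyl group, and incomplete cleavage of the hindered acetal on the C5 oxygen. Fallback, setting out from 27 and returning at 29: TESOTf and 2,2'-bipyridyl exchange the five acetals for triethylsilyl ethers to give (2S)-6-[(2R)-5-methyl-2-(prop-1-en-2-yl)hex-4-en-1-yl]-5,7-bis(triethylsilyloxy)-2-[2,4,6-tris(triethylsilyloxy)phenyl]-2,3-dihydro-4H-chromen-4-one F4. F4 is stable enough to be purified away from the bipyridinium salts and formaldehyde equivalents. The phenols are then released in a separate operation with Et3N·3HF in THF at 0 °C.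

Step 5. The likely failure is attack of the aluminium amide at the ring carbonyl of the auxiliary instead of the hindered exocyclic carbonyl, which opens the oxazolidinone. Fallback, setting out from 12 and returning at 13: LiOH/H2O2 in THF/H2O at 0 °C cleaves the exocyclic acyl group selectively to (2R)-2-{[2,6-bis(methoxymethoxy)-4-(triisopropylsilyloxy)phenyl]methyl}-5-methylhex-4-enoic acid F5 and returns 4. F5 is then coupled with MeNH(OMe)·HCl (EDC·HCl, HOBt, i-Pr2NEt, CH2Cl2).

Step 11. The likely failures are proton transfer to the hindered aryllithium 23, or migration of the silyl group from oxygen to the lithiated carbon, before the slow acylation takes place. Fallback, setting out from 19 and 17 and returning at 25: Wittig reaction of 19 with Ph3P=CHCHO gives (2E)-3-[2,4,6-tris(methoxymethoxy)phenyl]prop-2-enal F6. Aryllithium 23 (from 17 and n-BuLi at −78 °C) adds quickly to this non-enolisable aldehyde to give (2E)-1-{2,4-bis(methoxymethoxy)-3-[(2R)-5-methyl-2-(prop-1-en-2-yl)hex-4-en-1-yl]-6-(triisopropylsilyloxy)phenyl}-3-[2,4,6-tris(methoxymethoxy)phenyl]prop-2-en-1-ol F7 as a mixture of carbinol epimers. Oxidation of F7 with MnO2 in CH2Cl2 gives 25.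

## Further compounds

F1 | step 4 | (R)-4-benzyl-3-{3-[2,6-bis(methoxymethoxy)-4-(triisopropylsilyloxy)phenyl]propanoyl}oxazolidin-2-one | O=C(CCc1c(OCOC)cc(O[Si](C(C)C)(C(C)C)C(C)C)cc1OCOC)N1[C@H](Cc2ccccc2)COC1=O
F2 | step 13 | (2R)-5,7-bis(methoxymethoxy)-6-[(2R)-5-methyl-2-(prop-1-en-2-yl)hex-4-en-1-yl]-2-[2,4,6-tris(methoxymethoxy)phenyl]-2,3-dihydro-4H-chromen-4-one | C=C(C)[C@H](CC=C(C)C)Cc1c(OCOC)cc2c(c1OCOC)C(=O)C[C@H](c1c(OCOC)cc(OCOC)cc1OCOC)O2
F3 | step 13 | (2R,4R)-5,7-bis(methoxymethoxy)-6-[(2R)-5-methyl-2-(prop-1-en-2-yl)hex-4-en-1-yl]-2-[2,4,6-tris(methoxymethoxy)phenyl]-3,4-dihydro-2H-chromen-4-ol | C=C(C)[C@H](CC=C(C)C)Cc1c(OCOC)cc2c(c1OCOC)[C@H](O)C[C@H](c1c(OCOC)cc(OCOC)cc1OCOC)O2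
F4 | step 14 | (2S)-6-[(2R)-5-methyl-2-(prop-1-en-2-yl)hex-4-en-1-yl]-5,7-bis(triethylsilyloxy)-2-[2,4,6-tris(triethylsilyloxy)phenyl]-2,3-dihydro-4H-chromen-4-one | C=C(C)[C@H](CC=C(C)C)Cc1c(O[Si](CC)(CC)CC)cc2c(c1O[Si](CC)(CC)CC)C(=O)C[C@@H](c1c(O[Si](CC)(CC)CC)cc(O[Si](CC)(CC)CC)cc1O[Si](CC)(CC)CC)O2
F5 | step 5 | (2R)-2-{[2,6-bis(methoxymethoxy)-4-(triisopropylsilyloxy)phenyl]methyl}-5-methylhex-4-enoic acid | O=C(O)[C@H](CC=C(C)C)Cc1c(OCOC)cc(O[Si](C(C)C)(C(C)C)C(C)C)cc1OCOC
F6 | step 11 | (2E)-3-[2,4,6-tris(methoxymethoxy)phenyl]prop-2-enal | O=C/C=C/c1c(OCOC)cc(OCOC)cc1OCOC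
F7 | step 11 | (2E)-1-{2,4-bis(methoxymethoxy)-3-[(2R)-5-methyl-2-(prop-1-en-2-yl)hex-4-en-1-yl]-6-(triisopropylsilyloxy)phenyl}-3-[2,4,6-tris(methoxymethoxy)phenyl]prop-2-en-1-ol | C=C(C)[C@H](CC=C(C)C)Cc1c(OCOC)cc(O[Si](C(C)C)(C(C)C)C(C)C)c(C(O)/C=C/c2c(OCOC)cc(OCOC)cc2OCOC)c1OCOC
A1 | alternative 1 | (2S)-5,7-bis(tert-butyldimethylsilyloxy)-6-[(2R)-5-methyl-2-(prop-1-en-2-yl)hex-4-en-1-yl]-2-(2,4,6-triacetoxyphenyl)-2,3-dihydro-4H-chromen-4-one | C=C(C)[C@H](CC=C(C)C)Cc1c(O[Si](C)(C)C(C)(C)C)cc2c(c1O[Si](C)(C)C(C)(C)C)C(=O)C[C@@H](c1c(OC(C)=O)cc(OC(C)=O)cc1OC(C)=O)O2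
A2 | alternative 1 | (3S)-3-{3,5-bis(tert-butyldimethylsilyloxy)-4-[(2R)-5-methyl-2-(prop-1-en-2-yl)hex-4-en-1-yl]phenoxy}-3-(2,4,6-triacetoxyphenyl)propanoic acid | C=C(C)[C@H](CC=C(C)C)Cc1c(O[Si](C)(C)C(C)(C)C)cc(O[C@@H](CC(=O)O)c2c(OC(C)=O)cc(OC(C)=O)cc2OC(C)=O)cc1O[Si](C)(C)C(C)(C)C
A3 | alternative 2 | (3R)-5-(methoxymethoxy)-3-(3-methylbut-2-enyl)-7-(prop-2-enyloxy)chroman-2-one | O=C1[C@H](CC=C(C)C)Cc2c(OCOC)cc(OCC=C)cc2O1
A4 | alternative 2 | [2-(bromomethyl)-3-(methoxymethoxy)-5-(prop-2-en-1-yloxy)phenoxy](tert-butyl)dimethylsilane | BrCc1c(OCOC)cc(OCC=C)cc1O[Si](C)(C)C(C)(C)C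
A5 | alternative 2 | 5-(methoxymethoxy)-6-methylidene-3-(prop-2-en-1-yloxy)cyclohexa-2,4-dien-1-one | C=C1C(=O)C=C(OCC=C)C=C1OCOC
A6 | alternative 2 | 1-(1H-imidazol-1-yl)-5-methylhex-4-en-1-one | CC(C)=CCCC(=O)n1ccnc1
A7 | alternative 3 | 5-(methoxymethoxy)-2-[(2R)-5-methyl-2-(prop-1-en-2-yl)hex-4-enyl]-3-(triisopropylsilyloxy)phenol | C=C(C)[C@H](CC=C(C)C)Cc1c(O)cc(OCOC)cc1O[Si](C(C)C)(C(C)C)C(C)C
A8 | alternative 3 | 3-(methoxymethoxy)cyclobut-2-en-1-one | COCOC1=CC(=O)C1
A9 | alternative 3 | triisopropyl{[(4R)-7-methyl-4-(prop-1-en-2-yl)oct-6-en-1-yn-1-yl]oxy}silane | C=C(C)[C@H](CC=C(C)C)CC#CO[Si](C(C)C)(C(C)C)C(C)C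
A10 | alternative 3 | 3-(methoxymethoxy)buta-1,3-dien-1-one | C=C(OCOC)C=C=O
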